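## The problem

The target 30 is a linear octameric phlorotannin: eight oxygenated benzene rings (A to H) joined only by seven diaryl ether bonds, with twenty-one free hydroxyls and no carbon substituent. Ring A is a 2,4,6-trihydroxyphenyl end group. Rings B and D are 3,5-dihydroxy-1,4-dioxy rings whose C4 oxygen lies between two hydroxyls. Rings C, E and G are 3,4,5-trihydroxy-1,2-dioxy rings, ring F is a 3,4-dihydroxy-1,5-dioxy ring, and ring H is a 3,4,5-trihydroxyphenyl end group. There is no stereocentre, so nothing has to be set or relayed; the difficulty is regiochemical and steric. Most ether oxygens are flanked by ortho oxygen substituents. The D–O–E ether is flanked on both sides on both rings (two hydroxyls on ring D, the ring F oxygen and a hydroxyl on ring E), which puts it outside what copper catalysis or SNAr can be trusted to do on electron-rich arenes. The free polyphenol oxidises readily, above all in base, so every hydroxyl that is not being used must stay masked until the last step; the masked intermediates must in turn survive peracid, copper, radical bromination and alkoxide. The feature that opens the key step is that ring D is a phloroglucinol nucleus (oxygen on C1, C3, C5) with one extra oxygen on C4. This maps onto triacetic acid lactone 23: the C1 oxygen is the lactone's C4 oxygen, the C3 and C5 hydroxyls are its carbonyl and ring oxygens, and C4 is its methyl carbon. The D–O–E ether can therefore be made as an alkyl aryl ether at an sp3 carbon before ring D exists.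

## Retrosynthesis

**30 to 29.** Only O–methyl bonds are cut, nineteen of them. Methyl is preferred to benzyl because every building block is then purchasable or one step away, and because methyl ethers survive all the reagents of the route. The price is one forcing Lewis-acid step at the end, which diaryl ethers tolerate because they offer no sp3 carbon to bromide. The two ring D hydroxyls of 29 are free as they come from the key step and need no protection for one further step.

**29 to 27 (key disconnection).** Ring D is opened between C3 (hydroxyl-bearing) and C4 (bonded to the ring E oxygen), and the C5 oxygen is returned to a ring oxygen. This leads through the open keto ester 28 to the 2-pyranone 27.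
- The neighbouring cut, the aryl C–O bond of the D–O–E ether, would ask a doubly flanked phenoxide to attack a doubly flanked, unactivated aromatic carbon.
- In 27 the ring E oxygen sits on a methylene group and the ring C oxygen on a vinylogous ester carbon, so both hindered ethers become ordinary substitutions.
- 27 is an isomer of 29 and divides into pieces of three, one and four rings.
- The forward step needs an alkoxide to open the lactone at C2 before it exchanges the C4 aryloxy group, and the side-chain carbon must then acylate intramolecularly.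
- The plan is strengthened here by using Mg(OMe)2 as the only alkoxide (cold for the opening, warm for the closure) and by placing the doubly ortho-substituted ring C phenoxy group on C4.

**27 to 22 and 26; 26 to 14 and 25; 25 to 24 to 23.** The two C–O bonds at the pyranone are cut: the vinylic C4–O bond (phenol 22 plus bromide 26) and the CH2–O bond (phenol 14 plus dibromide 25). The order is fixed by the bromination. The side-chain bromine must be introduced by a radical reaction before any electron-rich arene is present, so 25 carries both leaving groups and the faster SN2 displacement is run first. 25 comes from 24, and 24 from triacetic acid lactone 23. The forward steps need site selectivity between a primary allylic and a vinylic bromide, then addition–elimination by a hindered phenoxide at an unhindered sp2 carbon.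

**14 back to 3.** The tetramer phenol is taken apart one ether at a time. In each cut the oxygen comes from a phenol and the carbon from an aryl bromide that is either unhindered or activated by an ortho formyl group. The formyl group then serves as the masked hydroxyl for the next ether (Baeyer–Villiger oxidation through formates 13, 10 and 6).
- 14 comes from aldehyde 12, and 12 from phenol 11 and bromoaldehyde 2.
- 11 comes from aldehyde 9, and 9 from phenol 7 and bromoaldehyde 8.
- 7 comes from aldehyde 5, and 5 from phenol 3 and bromoaldehyde 4.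

The opposite polarity at each bond would need aryl halides flanked by two donors and carrying no activator. The isomeric bromoaldehydes 2 and 4 deliver the trimethoxycatechol ring in its two orientations: 4 puts the incoming oxygen next to a methoxy group (ring G), 2 puts it next to a hydrogen (rings E and C). Each cycle removes one ring. It asks for a copper etherification that tolerates an aldehyde and for aryl rather than hydride migration in the oxidation, which the ortho and para oxygen donors provide.

**22 back to 15.** The same cycle is used: 22 comes from aldehyde 20 (formate 21), and 20 from phenol 19 and 2; 19 comes from aldehyde 17 (formate 18), and 17 from phenol 15 and bromoaldehyde 16. Ring A must be the nucleophile because its carbon is flanked by two methoxy groups, so assembly runs from ring A to ring C. The para formyl group of 16 activates the bromide and later becomes the hindered ring B oxygen between two methoxy groups.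

**2 to 1.** The formyl C–C bond is cut. The two free positions of 1 are equivalent, so formylation can give only 2.

## Roads not taken

**Alternative 1: squaric ester ring expansion builds ring E.**
- Cut: ring E itself, at its C2–C3 bond.
- Forward key step: the racemic cyclobutenone A1 (2-aryloxy-3,4-dimethoxy-4-(1-methoxyvinyl)cyclobutenone, aryl being the permethylated A–D tetramer) is heated. Four-electron ring opening gives a dienylketene; six-electron electrocyclisation and tautomerisation give the A–E pentamer A2 with one free hydroxyl on ring E.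
- Merits: the pentaoxygenated ring arises with defined regiochemistry and with exactly the hydroxyl needed next left free. The crowded D–O–E bond is again laid down on a non-aromatic carbon. The step is thermal, with no nucleophile present, so exchange of an aryloxy group cannot occur. In this respect it is better than step 16.
- Weak points: ring E is not the difficult ring, since 2 supplies the same unit in one coupling. The hindered A–D phenol must be built first and placed on the four-membered ring, and the alkenyl nucleophile must then choose between two similar carbonyl groups. After the expansion, rings F to H must still be attached to the hindered phenol of A2 by arylation. That needs an F–G–H aryl electrophile, which the phenol-based fragment chemistry does not deliver.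
- Comparison: the chosen plan offers convergence (three plus four rings joined at ring D by two substitutions), both large fragments used as phenols made by one repeating two-step cycle, and the inexpensive C6 unit 23.

**Alternative 2: aerobic ortho-oxygenation and phenol capture complete ring G.**
- Cut: two C–O bonds of ring G, one to a future hydroxyl oxygen and one to ring H.
- Forward key step: in the heptamer phenol A3, ring G is a 4-aryloxy-2-methoxyphenol. [Cu(MeCN)4]PF6 with N,N'-di-tert-butylethylenediamine under O2 oxygenates it to the ortho-quinone, phenol 3 adds, and reoxidation gives the quinone A4. Reduction and demethylation would then lead to 30.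
- Merits: one operation installs an oxygen and a hindered ether with no halide or aldehyde handle. For the G–H region this is shorter than the two-step cycle used here (steps 2 and 3).
- Weak points: the oxidation runs on a heptamer with six other electron-rich rings. Both the site of oxygenation and the site of phenol addition must be correct. The ring F aryloxy group of the quinone sits on a β-carbon and can be exchanged by the incoming phenoxide. The D–O–E ether still has to be made by other means, and the heptamer requires a long linear sequence.
- Comparison: the chosen plan's uncertain step uses no oxidant, its fragments come from robust chemistry, and it addresses the most hindered ether of the molecule.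

**Alternative 3: three-component ruthenium-activated etherification around ring B.**
- Cut: both ether bonds of ring B.
- Forward key step: on A5, the cyclopentadienylruthenium hexafluorophosphate complex of 2,5-dichloro-1,3-dimethoxybenzene (divalent ruthenium), the phenoxide of 15 displaces the unflanked chloride. The ring C phenoxide of the hexamer A6 then displaces the chloride between the methoxy groups, giving the complex A7. Decomplexation and demethylation would lead to 30.
- Merits: the cationic metal turns an electron-rich dichloroarene into an SNAr substrate under mild conditions. Two ethers, one of them tri-ortho-substituted, are formed in one pot with the hindered phenol 15 as nucleophile. For the A–B–C end this is shorter than steps 8 to 11.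
- Weak points: ruthenium is stoichiometric, and complexation and decomplexation add steps. The order of the two chloride displacements must be clean. The second displacement joins a hindered phenoxide to a doubly flanked carbon. A6 already contains the D–O–E ether, which this plan leaves unsolved. The metal must be removed from a molecule with eight electron-rich rings.
- Comparison: the chosen plan uses catalytic copper and a key step aimed directly at the D–O–E bond.

Key step: step 16

Assumption: rotation about the seven diaryl ether bonds is taken as fast at room temperature, so 30 has no stereogenic element. Ring letters run from the 2,4,6-trioxygenated end (ring A) to the 3,4,5-trioxygenated end (ring H).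

In steps 14 to 17, "ArE–O" is the aryloxy residue of phenol 14 (bonded through its ring E oxygen) and "ArC–O" is the aryloxy residue of phenol 22 (bonded through its ring C oxygen).

Step 1
Reactants: 1 5-bromo-1,2,3-trimethoxybenzene
Product: 2 6-bromo-2,3,4-trimethoxybenzaldehyde
Conditions: Cl2CHOMe, TiCl4, CH2Cl2, −10 to 0 °C; then ice, aq. HCl
Reagents that add atoms: dichloromethyl methyl ether COC(Cl)Cl; water O
Why: Rieche formylation; the only free positions of 1 are equivalent and lie ortho and para to methoxy groups, so a single aldehyde can form, and the low temperature limits TiCl4 cleavage of the methoxy group next to the new formyl group.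

Step 2
Reactants: 3 3,4,5-trimethoxyphenol; 4 2-bromo-3,4,5-trimethoxybenzaldehyde
Product: 5 3,4,5-trimethoxy-2-(3,4,5-trimethoxyphenoxy)benzaldehyde (G–H aldehyde)
Conditions: CuI (cat.), picolinic acid, K3PO4, DMSO, 90 °C, Ar
Reagents that add atoms: none
Why: Ullmann diaryl ether synthesis with monovalent copper; the ortho formyl group activates the bromide of 4 although it is flanked on both sides, and the phenol 3 is unhindered, the combination known for couplings of 2-bromo-3,4,5-trimethoxybenzoyl derivatives with phenols.

Step 3
Reactants: 5 G–H aldehyde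
Product: 7 3,4,5-trimethoxy-2-(3,4,5-trimethoxyphenoxy)phenol (G–H phenol), via aryl formate 6 (not isolated)
Conditions: mCPBA, CH2Cl2, 0 °C to rt; then K2CO3 (cat.), MeOH, rt
Reagents that add atoms: mCPBA O=C(OO)c1cccc(Cl)c1
Why: Baeyer–Villiger oxidation of an electron-rich benzaldehyde; the aryl group with ortho aryloxy and para methoxy donors migrates in preference to hydride, and methanolysis of formate 6 releases the phenol only after the peracid is consumed.

Step 4
Reactants: 7 G–H phenol; 8 3-bromo-4,5-dimethoxybenzaldehyde
Product: 9 3,4-dimethoxy-5-[3,4,5-trimethoxy-2-(3,4,5-trimethoxyphenoxy)phenoxy]benzaldehyde (F–G–H aldehyde)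
Conditions: CuI (cat.), picolinic acid, K3PO4, DMSO, 100 °C, Ar
Reagents that add atoms: none
Why: Ullmann diaryl ether synthesis; the phenol carries one ortho substituent and the bromide one ortho methoxy group, a degree of hindrance this ligand system is made for, and the non-enolisable aldehyde is inert to phosphate.

Step 5
Reactants: 9 F–G–H aldehyde
Product: 11 3,4-dimethoxy-5-[3,4,5-trimethoxy-2-(3,4,5-trimethoxyphenoxy)phenoxy]phenol (F–G–H phenol), via aryl formate 10 (not isolated)
Conditions: mCPBA, CH2Cl2, 0 °C to rt; then K2CO3 (cat.), MeOH, rt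
Reagents that add atoms: mCPBA O=C(OO)c1cccc(Cl)c1
Why: Baeyer–Villiger oxidation; the substrate is a 3,4,5-trioxygenated benzaldehyde of the kind from which 3 itself is made, the para methoxy group directing aryl migration.

Step 6
Reactants: 11 F–G–H phenol; 2 6-bromo-2,3,4-trimethoxybenzaldehyde
Product: 12 2,3,4-trimethoxy-6-{3,4-dimethoxy-5-[3,4,5-trimethoxy-2-(3,4,5-trimethoxyphenoxy)phenoxy]phenoxy}benzaldehyde (E–F–G–H aldehyde)
Conditions: CuI (cat.), picolinic acid, K3PO4, DMSO, 90 °C, Ar
Reagents that add atoms: none
Why: Ullmann diaryl ether synthesis between an unhindered phenol and a bromide activated by an ortho formyl group and flanked on one side only, the most favourable pairing of the series.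

Step 7
Reactants: 12 E–F–G–H aldehyde
Product: 14 2,3,4-trimethoxy-6-{3,4-dimethoxy-5-[3,4,5-trimethoxy-2-(3,4,5-trimethoxyphenoxy)phenoxy]phenoxy}phenol (E–F–G–H phenol), via aryl formate 13 (not isolated)
Conditions: mCPBA, CH2Cl2, 0 °C to rt; then K2CO3 (cat.), MeOH, rt
Reagents that add atoms: mCPBA O=C(OO)c1cccc(Cl)c1
Why: Baeyer–Villiger oxidation; a benzaldehyde with two ortho oxygens and a para methoxy group is the fastest class for aryl migration, and the product is the hindered ring E phenol needed for step 14.

Step 8
Reactants: 15 2,4,6-trimethoxyphenol; 16 4-bromo-2,6-dimethoxybenzaldehyde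
Product: 17 2,6-dimethoxy-4-(2,4,6-trimethoxyphenoxy)benzaldehyde (A–B aldehyde)
Conditions: CuI (cat.), picolinic acid, K3PO4, DMSO, 90 °C, Ar (degassed)
Reagents that add atoms: none
Why: Ullmann diaryl ether synthesis; the doubly ortho-substituted phenol 15 meets an unhindered bromide activated by a para formyl group, and exclusion of oxygen protects the easily oxidised phenoxide.

Step 9
Reactants: 17 A–B aldehyde
Product: 19 2,6-dimethoxy-4-(2,4,6-trimethoxyphenoxy)phenol (A–B phenol), via aryl formate 18 (not isolated)
Conditions: mCPBA, CH2Cl2, 0 °C; then K2CO3 (cat.), MeOH, rt, Ar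
Reagents that add atoms: mCPBA O=C(OO)c1cccc(Cl)c1
Why: Baeyer–Villiger oxidation of a 2,6-dimethoxy-4-aryloxybenzaldehyde; the para-aryloxyphenol 19 is formed only in the methanolysis, after the oxidant is gone, so it is not taken on to a quinone.

Step 10
Reactants: 19 A–B phenol; 2 6-bromo-2,3,4-trimethoxybenzaldehyde
Product: 20 6-[2,6-dimethoxy-4-(2,4,6-trimethoxyphenoxy)phenoxy]-2,3,4-trimethoxybenzaldehyde (A–B–C aldehyde)
Conditions: CuI (cat.), picolinic acid, K3PO4, DMSO, 100 °C, Ar (degassed)
Reagents that add atoms: none
Why: Ullmann diaryl ether synthesis; the hindered 2,6-dimethoxyphenoxide is paired with the ortho-formyl-activated bromide 2, whose reacting carbon has a hydrogen on its other side, and gives the tri-ortho-substituted B–O–C ether.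

Step 11
Reactants: 20 A–B–C aldehyde
Product: 22 6-[2,6-dimethoxy-4-(2,4,6-trimethoxyphenoxy)phenoxy]-2,3,4-trimethoxyphenol (A–B–C phenol), via aryl formate 21 (not isolated)
Conditions: mCPBA, CH2Cl2, 0 °C; then K2CO3 (cat.), MeOH, rt
Reagents that add atoms: mCPBA O=C(OO)c1cccc(Cl)c1
Why: Baeyer–Villiger oxidation as in step 7; oxidation of the very electron-rich formyl-bearing ring is faster at 0 °C than attack of the peracid on the other arenes.

Step 12
Reactants: 23 4-hydroxy-6-methyl-2H-pyran-2-one (triacetic acid lactone)
Product: 24 4-bromo-6-methyl-2H-pyran-2-one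
Conditions: Bu4NBr, P2O5, toluene, 100 °C
Reagents that add atoms: tetrabutylammonium bromide CCCC[N+](CCCC)(CCCC)CCCC.[Br-]
Why: Dehydroxy-bromination of a vinylogous acid; phosphorylation of the C4 hydroxyl followed by addition–elimination of bromide is the established preparation of this bromide.

Step 13
Reactants: 24 4-bromo-6-methyl-2H-pyran-2-one
Product: 25 4-bromo-6-(bromomethyl)-2H-pyran-2-one
Conditions: NBS, AIBN (cat.), PhCF3, 85 °C
Reagents that add atoms: N-bromosuccinimide O=C1CCC(=O)N1Br
Why: Wohl–Ziegler bromination; the C6 methyl group is allylic to the ring diene and gives a stabilised radical, while the electron-poor bromopyranone ring resists ionic bromination.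

Step 14
Reactants: 14 E–F–G–H phenol; 25 4-bromo-6-(bromomethyl)-2H-pyran-2-one
Product: 26 4-bromo-6-[(ArE-oxy)methyl]-2H-pyran-2-one
Conditions: K2CO3, acetone, 0 °C to rt
Reagents that add atoms: none
Why: Williamson ether synthesis; SN2 displacement of the primary allylic bromide by a hindered phenoxide under mild carbonate conditions is faster than addition–elimination at the vinylic C4 bromide, which needs a stronger base or heat.

Step 15
Reactants: 26 4-bromo-6-[(ArE-oxy)methyl]-2H-pyran-2-one; 22 A–B–C phenol
Product: 27 4-(ArC-oxy)-6-[(ArE-oxy)methyl]-2H-pyran-2-one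
Conditions: Cs2CO3, DMF, rt to 40 °C
Reagents that add atoms: none
Why: Nucleophilic vinylic substitution by addition–elimination at C4 of a 4-bromo-2-pyranone, a vinylogous acyl bromide that takes oxygen, nitrogen and sulfur nucleophiles; the hindered oxygen attacks an unhindered sp2 carbon, so the crowding of ring C costs little.

Step 16
Reactants: 27 4-(ArC-oxy)-6-[(ArE-oxy)methyl]-2H-pyran-2-one
Product: 29 2-(ArE-oxy)-5-(ArC-oxy)benzene-1,3-diol (octamer with free resorcinol hydroxyls on ring D and nineteen methyl ethers), via keto ester 28 (not isolated)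
Conditions: Mg(OMe)2, MeOH–THF, 0 °C, then 55 °C, Ar; cold aq. HCl
Reagents that add atoms: none
Why: Magnesium methoxide, bound to the lactone carbonyl, delivers methoxide to C2 of 27 and opens the ring to the magnesium enolate of keto ester 28, in which the ester and the ketone-bearing chain remain cis on the double bond as the lactone held them. Proton transfer gives the enolate at the aryloxy-bearing methylene carbon, favoured because the aryloxy group acidifies that carbon and because the ketone oxygen and the ring E ether oxygen can chelate magnesium; this carbon attacks the ester carbonyl in a 6-(enolendo)-exo-trig Claisen closure that forms the C3–C4 bond of ring D. Loss of methoxide gives a cyclohexenedione that enolises at once to the resorcinol, so C-acylation is irreversible, whereas O-acylation only returns 27. The closest known reaction type is the alkoxide-induced conversion of 4-alkoxy-6-methyl-2-pyranones (ethers of triacetic acid lactone) into 5-alkoxyresorcinols; here both oxygens are aryl ethers and the nucleophilic carbon carries one of them. No stereocentre is formed. The selectivity needed is attack at C2 ahead of addition–elimination at C4, which would expel the ring C phenoxide; it rests on the chelating, weakly dissociated magnesium alkoxide, on the two ortho substituents of ring C that shield C4, and on the fact that opened 28 exists as an enolate that no longer accepts methoxide at its aryloxy-bearing alkene carbon or at its ketone.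

Step 17
Reactants: 29 nonadeca-O-methyl octamer
Product: 30 target octamer CNP0309601.0 (all twenty-one hydroxyls free)
Conditions: BBr3 (excess), CH2Cl2, −78 °C to rt, Ar; then MeOH, H2O
Reagents that add atoms: none
Why: Lewis-acid cleavage of aryl methyl ethers; boron binds each methoxy oxygen and bromide removes the methyl group by SN2, a path closed to the diaryl ether bonds, and the two free hydroxyls of ring D only consume reagent.

## Compound list

1 | 5-bromo-1,2,3-trimethoxybenzene | COc1cc(Br)cc(OC)c1OC | starting material
2 | 6-bromo-2,3,4-trimethoxybenzaldehyde | O=Cc1c(Br)cc(OC)c(OC)c1OC | intermediate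
3 | 3,4,5-trimethoxyphenol | COc1cc(O)cc(OC)c1OC | starting material
4 | 2-bromo-3,4,5-trimethoxybenzaldehyde | O=Cc1cc(OC)c(OC)c(OC)c1Br | starting material
5 | 3,4,5-trimethoxy-2-(3,4,5-trimethoxyphenoxy)benzaldehyde (G–H aldehyde) | O=Cc1cc(OC)c(OC)c(OC)c1Oc1cc(OC)c(OC)c(OC)c1 | intermediate
6 | 3,4,5-trimethoxy-2-(3,4,5-trimethoxyphenoxy)phenyl formate | O=COc1cc(OC)c(OC)c(OC)c1Oc1cc(OC)c(OC)c(OC)c1 | intermediate
7 | 3,4,5-trimethoxy-2-(3,4,5-trimethoxyphenoxy)phenol (G–H phenol) | Oc1cc(OC)c(OC)c(OC)c1Oc1cc(OC)c(OC)c(OC)c1 | intermediate
8 | 3-bromo-4,5-dimethoxybenzaldehyde | O=Cc1cc(Br)c(OC)c(OC)c1 | starting material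
9 | 3,4-dimethoxy-5-[3,4,5-trimethoxy-2-(3,4,5-trimethoxyphenoxy)phenoxy]benzaldehyde (F–G–H aldehyde) | O=Cc1cc(OC)c(OC)c(Oc2cc(OC)c(OC)c(OC)c2Oc2cc(OC)c(OC)c(OC)c2)c1 | intermediate
10 | 3,4-dimethoxy-5-[3,4,5-trimethoxy-2-(3,4,5-trimethoxyphenoxy)phenoxy]phenyl formate | O=COc1cc(OC)c(OC)c(Oc2cc(OC)c(OC)c(OC)c2Oc2cc(OC)c(OC)c(OC)c2)c1 | intermediate
11 | 3,4-dimethoxy-5-[3,4,5-trimethoxy-2-(3,4,5-trimethoxyphenoxy)phenoxy]phenol (F–G–H phenol) | Oc1cc(OC)c(OC)c(Oc2cc(OC)c(OC)c(OC)c2Oc2cc(OC)c(OC)c(OC)c2)c1 | intermediate
12 | 2,3,4-trimethoxy-6-{3,4-dimethoxy-5-[3,4,5-trimethoxy-2-(3,4,5-trimethoxyphenoxy)phenoxy]phenoxy}benzaldehyde (E–F–G–H aldehyde) | O=Cc1c(Oc2cc(OC)c(OC)c(Oc3cc(OC)c(OC)c(OC)c3Oc3cc(OC)c(OC)c(OC)c3)c2)cc(OC)c(OC)c1OC | intermediate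
13 | 2,3,4-trimethoxy-6-{3,4-dimethoxy-5-[3,4,5-trimethoxy-2-(3,4,5-trimethoxyphenoxy)phenoxy]phenoxy}phenyl formate | O=COc1c(Oc2cc(OC)c(OC)c(Oc3cc(OC)c(OC)c(OC)c3Oc3cc(OC)c(OC)c(OC)c3)c2)cc(OC)c(OC)c1OC | intermediate
14 | 2,3,4-trimethoxy-6-{3,4-dimethoxy-5-[3,4,5-trimethoxy-2-(3,4,5-trimethoxyphenoxy)phenoxy]phenoxy}phenol (E–F–G–H phenol) | Oc1c(Oc2cc(OC)c(OC)c(Oc3cc(OC)c(OC)c(OC)c3Oc3cc(OC)c(OC)c(OC)c3)c2)cc(OC)c(OC)c1OC | intermediate
15 | 2,4,6-trimethoxyphenol | COc1cc(OC)c(O)c(OC)c1 | starting material
16 | 4-bromo-2,6-dimethoxybenzaldehyde | O=Cc1c(OC)cc(Br)cc1OC | starting material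
17 | 2,6-dimethoxy-4-(2,4,6-trimethoxyphenoxy)benzaldehyde (A–B aldehyde) | COc1cc(OC)c(Oc2cc(OC)c(C=O)c(OC)c2)c(OC)c1 | intermediate
18 | 2,6-dimethoxy-4-(2,4,6-trimethoxyphenoxy)phenyl formate | COc1cc(OC)c(Oc2cc(OC)c(OC=O)c(OC)c2)c(OC)c1 | intermediate
19 | 2,6-dimethoxy-4-(2,4,6-trimethoxyphenoxy)phenol (A–B phenol) | COc1cc(OC)c(Oc2cc(OC)c(O)c(OC)c2)c(OC)c1 | intermediate
20 | 6-[2,6-dimethoxy-4-(2,4,6-trimethoxyphenoxy)phenoxy]-2,3,4-trimethoxybenzaldehyde (A–B–C aldehyde) | COc1cc(OC)c(Oc2cc(OC)c(Oc3cc(OC)c(OC)c(OC)c3C=O)c(OC)c2)c(OC)c1 | intermediate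
21 | 6-[2,6-dimethoxy-4-(2,4,6-trimethoxyphenoxy)phenoxy]-2,3,4-trimethoxyphenyl formate | COc1cc(OC)c(Oc2cc(OC)c(Oc3cc(OC)c(OC)c(OC)c3OC=O)c(OC)c2)c(OC)c1 | intermediate
22 | 6-[2,6-dimethoxy-4-(2,4,6-trimethoxyphenoxy)phenoxy]-2,3,4-trimethoxyphenol (A–B–C phenol) | COc1cc(OC)c(Oc2cc(OC)c(Oc3cc(OC)c(OC)c(OC)c3O)c(OC)c2)c(OC)c1 | intermediate
23 | 4-hydroxy-6-methyl-2H-pyran-2-one (triacetic acid lactone) | CC1=CC(O)=CC(=O)O1 | starting material
24 | 4-bromo-6-methyl-2H-pyran-2-one | CC1=CC(Br)=CC(=O)O1 | intermediate
25 | 4-bromo-6-(bromomethyl)-2H-pyran-2-one | BrCC1=CC(Br)=CC(=O)O1 | intermediate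
26 | 4-bromo-6-[(ArE-oxy)methyl]-2H-pyran-2-one (ArE–O from 14) | O=C1C=C(Br)C=C(COc2c(Oc3cc(OC)c(OC)c(Oc4cc(OC)c(OC)c(OC)c4Oc4cc(OC)c(OC)c(OC)c4)c3)cc(OC)c(OC)c2OC)O1 | intermediate
27 | 4-(ArC-oxy)-6-[(ArE-oxy)methyl]-2H-pyran-2-one (ArC–O from 22, ArE–O from 14) | COc1cc(OC)c(Oc2cc(OC)c(Oc3cc(OC)c(OC)c(OC)c3OC3=CC(=O)OC(COc4c(Oc5cc(OC)c(OC)c(Oc6cc(OC)c(OC)c(OC)c6Oc6cc(OC)c(OC)c(OC)c6)c5)cc(OC)c(OC)c4OC)=C3)c(OC)c2)c(OC)c1 | intermediate
28 | methyl (2E)-3-(ArC-oxy)-6-(ArE-oxy)-5-oxohex-2-enoate | COc1cc(OC)c(Oc2cc(OC)c(Oc3cc(OC)c(OC)c(OC)c3O/C(CC(=O)COc3c(Oc4cc(OC)c(OC)c(Oc5cc(OC)c(OC)c(OC)c5Oc5cc(OC)c(OC)c(OC)c5)c4)cc(OC)c(OC)c3OC)=C/C(=O)OC)c(OC)c2)c(OC)c1 | intermediate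
29 | 2-(ArE-oxy)-5-(ArC-oxy)benzene-1,3-diol (octamer, ring D free resorcinol, nineteen methyl ethers) | COc1cc(OC)c(Oc2cc(OC)c(Oc3cc(OC)c(OC)c(OC)c3Oc3cc(O)c(Oc4c(Oc5cc(OC)c(OC)c(Oc6cc(OC)c(OC)c(OC)c6Oc6cc(OC)c(OC)c(OC)c6)c5)cc(OC)c(OC)c4OC)c(O)c3)c(OC)c2)c(OC)c1 | intermediate
30 | CNP0309601.0, octamer with twenty-one free hydroxyls | Oc1cc(O)c(Oc2cc(O)c(Oc3cc(O)c(O)c(O)c3Oc3cc(O)c(Oc4c(Oc5cc(O)c(O)c(Oc6cc(O)c(O)c(O)c6Oc6cc(O)c(O)c(O)c6)c5)cc(O)c(O)c4O)c(O)c3)c(O)c2)c(O)c1 | target

## Step count and least certain steps

Total: 17 steps. Longest linear sequence: 10 steps (steps 2 to 7, then 14, 15, 16 and 17; from 3 to 30).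

**Step 16 (key step).** The most likely failure is exchange of the aryloxy group at C4 of 27 for methoxide by addition–elimination, since the ring C phenoxide is the better leaving group; this can happen before or beside lactone opening. At the stage of 28, methoxide may instead cleave the activated ketone (retro-Claisen fragmentation), because the enolate needed for closure is the minor tautomer and closure may be slow. The fallback assembles 28 without any pyranone meeting an alkoxide and closes it with an amide base. It sets out from phenols 22 and 14. Conjugate addition of 22 to methyl but-2-ynoate (DABCO, THF) should give methyl (2E)-3-(ArC-oxy)but-2-enoate F1. Alkylation of 14 with 2-chloro-N-methoxy-N-methylacetamide (K2CO3, NaI, acetone) should give N-methoxy-N-methyl-2-(ArE-oxy)acetamide F2. The lithium dienolate of F1 (LDA, THF, −78 °C) is acylated at its terminal carbon by F2 to give 28, which is isolated this time and closed with LiHMDS in THF as a dianion Claisen condensation. The sequence returns to the route at 28 and, after closure, at 29.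

**Step 14.** The most likely failure is loss of site selectivity: the phenoxide of 14 may add to the vinylic C4 terminus of 25 as well as displace the primary bromide, giving misplaced or double substitution. The fallback forms the ether by a Mitsunobu reaction, in which no free phenoxide is present. It sets out from 25: silver-assisted hydrolysis (AgNO3, aqueous acetone) should give 4-bromo-6-(hydroxymethyl)-2H-pyran-2-one F3, which is condensed with 14 (PPh3 and DIAD premixed, THF, 0 °C). It returns at 26.

**Step 10.** The most likely failure is slow C–O bond formation at copper for the 2,6-dimethoxyphenoxide of 19, so that reduction of the bromide of 2 and oxidative loss of the electron-rich phenol take over. The fallback changes metal and mechanism: palladium-catalysed C–O coupling (Pd(OAc)2, t-BuXPhos, K3PO4, toluene, 100 °C). A zerovalent palladium species adds to the C–Br bond of 2, and the bulky biarylphosphine forces reductive elimination of the hindered ether. It sets out from 19 and 2, returns at 20 and makes no new compound (F0).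

**Step 17.** The most likely failure is incomplete cleavage (borate esters of neighbouring oxygens slow the last demethylations) together with oxidative degradation of the free polyphenol during isolation. The fallback isolates the product through its peracetate. It sets out from 29: after the BBr3 treatment and methanolysis of the borates, the crude product is acetylated (Ac2O, pyridine) to the henicosa-O-acetyl octamer F4. This is stable and can be purified on silica and, if needed, resubmitted. Acid methanolysis (AcCl in MeOH, rt, Ar) then returns the route at 30.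

## Further compounds

F1 | step 16 | methyl (2E)-3-(ArC-oxy)but-2-enoate (ArC–O from 22) | COc1cc(OC)c(Oc2cc(OC)c(Oc3cc(OC)c(OC)c(OC)c3O/C(C)=C/C(=O)OC)c(OC)c2)c(OC)c1
F2 | step 16 | N-methoxy-N-methyl-2-(ArE-oxy)acetamide (ArE–O from 14) | CON(C)C(=O)COc1c(Oc2cc(OC)c(OC)c(Oc3cc(OC)c(OC)c(OC)c3Oc3cc(OC)c(OC)c(OC)c3)c2)cc(OC)c(OC)c1OC
F3 | step 14 | 4-bromo-6-(hydroxymethyl)-2H-pyran-2-one | OCC1=CC(Br)=CC(=O)O1
F0 | step 10 | none | none
F4 | step 17 | henicosa-O-acetyl derivative of 30 | CC(=O)Oc1cc(OC(C)=O)c(Oc2cc(OC(C)=O)c(Oc3cc(OC(C)=O)c(OC(C)=O)c(OC(C)=O)c3Oc3cc(OC(C)=O)c(Oc4c(Oc5cc(OC(C)=O)c(OC(C)=O)c(Oc6cc(OC(C)=O)c(OC(C)=O)c(OC(C)=O)c6Oc6cc(OC(C)=O)c(OC(C)=O)c(OC(C)=O)c6)c5)cc(OC(C)=O)c(OC(C)=O)c4OC(C)=O)c(OC(C)=O)c3)c(OC(C)=O)c2)c(OC(C)=O)c1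
A1 | alternative 1 | 2-(A–D tetramer aryloxy)-3,4-dimethoxy-4-(1-methoxyvinyl)cyclobut-2-en-1-one (racemic) | COc1cc(OC)c(Oc2cc(OC)c(Oc3cc(OC)c(OC)c(OC)c3Oc3cc(OC)c(OC4=C(OC)C(OC)(C(=C)OC)C4=O)c(OC)c3)c(OC)c2)c(OC)c1
A2 | alternative 1 | A–E pentamer with free hydroxyl at C2 of ring E | COc1cc(OC)c(Oc2cc(OC)c(Oc3cc(OC)c(OC)c(OC)c3Oc3cc(OC)c(Oc4c(O)cc(OC)c(OC)c4OC)c(OC)c3)c(OC)c2)c(OC)c1
A3 | alternative 2 | A–G heptamer phenol, ring G a 4-aryloxy-2-methoxyphenol | COc1cc(OC)c(Oc2cc(OC)c(Oc3cc(OC)c(OC)c(OC)c3Oc3cc(OC)c(Oc4c(Oc5cc(OC)c(OC)c(Oc6ccc(O)c(OC)c6)c5)cc(OC)c(OC)c4OC)c(OC)c3)c(OC)c2)c(OC)c1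
A4 | alternative 2 | octamer with ring G as 3-methoxy-4,5-bis(aryloxy)-ortho-quinone | COc1cc(OC)c(Oc2cc(OC)c(Oc3cc(OC)c(OC)c(OC)c3Oc3cc(OC)c(Oc4c(Oc5cc(OC)c(OC)c(OC6=CC(=O)C(=O)C(OC)=C6Oc6cc(OC)c(OC)c(OC)c6)c5)cc(OC)c(OC)c4OC)c(OC)c3)c(OC)c2)c(OC)c1
A5 | alternative 3 | cyclopentadienylruthenium hexafluorophosphate complex of 2,5-dichloro-1,3-dimethoxybenzene | COc1cc(Cl)cc(OC)c1Cl.[CH-]1C=CC=C1.[Ru+2].F[P-](F)(F)(F)(F)F
A6 | alternative 3 | C–H hexamer phenol with free hydroxyl on ring C | Oc1cc(OC)c(OC)c(OC)c1Oc1cc(OC)c(Oc2c(Oc3cc(OC)c(OC)c(Oc4cc(OC)c(OC)c(OC)c4Oc4cc(OC)c(OC)c(OC)c4)c3)cc(OC)c(OC)c2OC)c(OC)c1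
A7 | alternative 3 | cyclopentadienylruthenium hexafluorophosphate complex of the permethylated octamer, bound at ring B | COc1cc(OC)c(Oc2cc(OC)c(Oc3cc(OC)c(OC)c(OC)c3Oc3cc(OC)c(Oc4c(Oc5cc(OC)c(OC)c(Oc6cc(OC)c(OC)c(OC)c6Oc6cc(OC)c(OC)c(OC)c6)c5)cc(OC)c(OC)c4OC)c(OC)c3)c(OC)c2)c(OC)c1.[CH-]1C=CC=C1.[Ru+2].F[P-](F)(F)(F)(F)F
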